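The target is a butyrolactone (ring atoms O1, C2, C3, C4, C5) whose C3 carries a hydroxyl oxygen and a guaiacylmethyl carbon, the same pair of atoms that flanks the C–O bond of a benzylic ether. Both C3 bonds are therefore cut back to a C3 carbene and the symmetrical bis(4-benzyloxy-3-methoxybenzyl) ether. In one operation a copper carbene made from the 3-diazo lactone is trapped by the ether oxygen, and a [1,2]-Stevens shift moves one arylmethyl group from oxygen to C3, anti to the C4 arm. The precursor is (R)-3-diazo-4-(4-benzyloxy-3,5-dimethoxybenzyl)butyrolactone, whose only stereocentre comes from an asymmetric hydrogenation; a single hydrogenolysis then frees the carbinol and both phenols.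

Key step: step 8

Assumption: the (4S,5S) antipode of MOD-DIOP is taken to give the (R)-acid 6 in step 3, as is usual for itaconate-type half-esters; should a first run show the opposite sense, the (4R,5R) ligand is used and nothing else changes.

Step 1
Reactants: 1 syringaldehyde (4-hydroxy-3,5-dimethoxybenzaldehyde)
Product: 2 4-(benzyloxy)-3,5-dimethoxybenzaldehyde
Conditions: BnBr, K2CO3, DMF, 60 °C
Reagents that add atoms: benzyl bromide, BrCc1ccccc1
Why: Williamson O-alkylation of the phenoxide; the benzyl ether survives the basic and reducing steps ahead and leaves in the final hydrogenolysis.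

Step 2
Reactants: 2 4-(benzyloxy)-3,5-dimethoxybenzaldehyde; 3 dimethyl succinate
Product: 5 (E)-4-[4-(benzyloxy)-3,5-dimethoxyphenyl]-3-(methoxycarbonyl)but-3-enoic acid, via Stobbe lactone 4 (not isolated)
Conditions: NaOMe, MeOH, reflux; then aq. HCl
Reagents that add atoms: none
Why: Stobbe condensation: the succinate enolate adds to the aldehyde, the aldolate closes onto the distal ester to give lactone 4, and base-induced E1cB opening of 4 should deliver the half-ester with the aryl group trans to the conjugated ester (E).

Step 3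
Reactants: 5 (E)-4-[4-(benzyloxy)-3,5-dimethoxyphenyl]-3-(methoxycarbonyl)but-3-enoic acid
Product: 6 (R)-4-[4-(benzyloxy)-3,5-dimethoxyphenyl]-3-(methoxycarbonyl)butanoic acid
Conditions: H2 (1 atm), [Rh(cod)Cl]2 (0.5 mol%), (4S,5S)-MOD-DIOP (1.1 mol%), Et3N (1 equiv), MeOH, 30 °C; then aq. HCl
Reagents that add atoms: none
Why: Rhodium-bisphosphine asymmetric hydrogenation of an itaconate-type half-ester: carboxylate and alkene chelate rhodium and the C2-symmetric ligand selects the alkene face, which sets the R centre that becomes C4 of the lactone, while aryl benzyl ethers are inert to the homogeneous catalyst.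

Step 4
Reactants: 6 (R)-4-[4-(benzyloxy)-3,5-dimethoxyphenyl]-3-(methoxycarbonyl)butanoic acid
Product: 8 (R)-4-[4-(benzyloxy)-3,5-dimethoxybenzyl]dihydrofuran-2(3H)-one, via hydroxy acid 7 (not isolated)
Conditions: KOH (1 equiv), EtOH, 0 °C; Ca(BH4)2 (from CaCl2 and NaBH4), EtOH, −10 °C to rt; then 3 M HCl, rt
Reagents that add atoms: none
Why: Chemoselective borohydride reduction: Ca(BH4)2 reduces the methyl ester while the potassium carboxylate is untouched, and on acidification hydroxy acid 7 closes to the five-membered lactone by intramolecular esterification without involving the stereocentre.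

Step 5
Reactants: 8 (R)-4-[4-(benzyloxy)-3,5-dimethoxybenzyl]dihydrofuran-2(3H)-one
Product: 10 (R)-4-[4-(benzyloxy)-3,5-dimethoxybenzyl]-3-diazodihydrofuran-2(3H)-one, via 3-trifluoroacetyl lactone 9 (not isolated)
Conditions: LiN(SiMe3)2, THF, −78 °C, then CF3CO2CH2CF3; aq. HCl work-up; MsN3, Et3N, H2O (1 equiv), MeCN, rt
Reagents that add atoms: 2,2,2-trifluoroethyl trifluoroacetate, O=C(OCC(F)(F)F)C(F)(F)F (its acyl group is carried by 9 only); methanesulfonyl azide, CS(=O)(=O)N=[N+]=[N-]
Why: Deacylative Regitz diazo transfer in its detrifluoroacetylative form: Claisen trifluoroacetylation activates C3, the enolate of 9 adds to the sulfonyl azide and the trifluoroacetyl group leaves as the N-sulfonyl amide, while C4 is not acidic and keeps its configuration.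

Step 6
Reactants: 11 4-(benzyloxy)-3-methoxybenzyl alcohol
Product: 12 4-(benzyloxy)-3-methoxybenzyl chloride
Conditions: SOCl2, CH2Cl2, 0 °C to rt
Reagents that add atoms: thionyl chloride, O=S(Cl)Cl
Why: Chlorination of an electron-rich benzylic alcohol with thionyl chloride, which should be fast at 0 °C; the chloride is used promptly in step 7.

Step 7
Reactants: 11 4-(benzyloxy)-3-methoxybenzyl alcohol; 12 4-(benzyloxy)-3-methoxybenzyl chloride
Product: 13 bis[4-(benzyloxy)-3-methoxybenzyl] ether
Conditions: NaH, THF/DMF, 0 °C, then 12, n-Bu4NI (cat.), rt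
Reagents that add atoms: none
Why: Williamson ether synthesis under basic conditions, preferred to acid-catalysed dehydration because acid would ionise these electron-rich benzylic alcohols and lead to Friedel–Crafts oligomers of the cyclotriveratrylene type.

Step 8
Reactants: 10 (R)-4-[4-(benzyloxy)-3,5-dimethoxybenzyl]-3-diazodihydrofuran-2(3H)-one; 13 bis[4-(benzyloxy)-3-methoxybenzyl] ether
Product: 16 (3S,4S)-3-[4-(benzyloxy)-3-methoxybenzyl]-3-{[4-(benzyloxy)-3-methoxybenzyl]oxy}-4-[4-(benzyloxy)-3,5-dimethoxybenzyl]dihydrofuran-2(3H)-one, via copper carbene 14 (not isolated), via oxonium ylide 15 (not isolated)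
Conditions: Cu(hfacac)2 (10 mol%), 13 (4 equiv), CH2Cl2, 40 °C, 10 added over 8 h
Reagents that add atoms: none
Why: Proposed new method: Cu(hfacac)2 (copper bis(hexafluoroacetylacetonate)), which is thought to act after reduction to a monovalent copper species by the diazo compound, expels N2 from 10 to give the electrophilic carbene 14; the central ether oxygen of 13 adds to its C3, and the oxonium ylide 15, a planar lactone enolate, undergoes a [1,2]-Stevens shift in which one O–CH2 bond breaks homolytically and the arylmethyl radical recombines at C3 inside the solvent cage, so that C3–O and C3–CH2 arise from one ether. The closest known reaction type is the copper-catalysed oxonium ylide [1,2]-benzyl shift of diazo ketones that carry a tethered benzyl ether, together with intermolecular ylide reactions of α-diazo lactones; capture of an acyclic dibenzyl ether by a lactone carbene followed by the shift is not established. No ring is closed. The new stereocentre C3 is controlled by the C4 substituent: the 4-benzyloxy-3,5-dimethoxybenzyl arm screens one face of the planar ylide, so the migrating group should bond anti to it, which places the two arylmethyl groups trans and the oxygen cis to the C4 arm (3S,4S). The step needs chemoselectivity for ylide formation over 1,2-hydride shift from C4–H (butenolide) and over benzylic C–H insertion, and it rests on substrate features: the central dialkyl ether oxygen of 13 is the most basic and least hindered oxygen present, 13 has no β-hydrogen so the ylide cannot eliminate, and the para-alkoxy group weakens the O–CH2 bond so that the shift should outrun reversal of the ylide; the fourfold excess of 13 and the slow addition of 10 support this and suppress carbene dimerisation. Because 13 is symmetrical either arylmethyl group can migrate to the same product, and the group left on oxygen is a hydrogenolysable protecting group.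

Step 9
Reactants: 16 (3S,4S)-3-[4-(benzyloxy)-3-methoxybenzyl]-3-{[4-(benzyloxy)-3-methoxybenzyl]oxy}-4-[4-(benzyloxy)-3,5-dimethoxybenzyl]dihydrofuran-2(3H)-one
Product: 17 (3S,4S)-3-hydroxy-3-(4-hydroxy-3-methoxybenzyl)-4-(4-hydroxy-3,5-dimethoxybenzyl)dihydrofuran-2(3H)-one
Conditions: H2 (1 atm), Pd(OH)2/C, EtOAc/EtOH, AcOH (cat.), rt
Reagents that add atoms: none
Why: Palladium-catalysed hydrogenolysis of benzylic C–O bonds: the three aryl benzyl ethers and the benzylic C–O bond of the tertiary ether (activated by its para oxygen) should be cleaved, whereas benzylic C–C bonds, methyl ethers, the lactone and both stereocentres are not affected.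

Compound list
1 | syringaldehyde (4-hydroxy-3,5-dimethoxybenzaldehyde) | COc1cc(C=O)cc(OC)c1O | starting material
2 | 4-(benzyloxy)-3,5-dimethoxybenzaldehyde | COc1cc(C=O)cc(OC)c1OCc1ccccc1 | intermediate
3 | dimethyl succinate | COC(=O)CCC(=O)OC | starting material
4 | methyl 2-[4-(benzyloxy)-3,5-dimethoxyphenyl]-5-oxotetrahydrofuran-3-carboxylate (Stobbe lactone; diastereomer mixture) | COC(=O)C1CC(=O)OC1c1cc(OC)c(OCc2ccccc2)c(OC)c1 | intermediate (not isolated)
5 | (E)-4-[4-(benzyloxy)-3,5-dimethoxyphenyl]-3-(methoxycarbonyl)but-3-enoic acid | COC(=O)/C(CC(=O)O)=C/c1cc(OC)c(OCc2ccccc2)c(OC)c1 | intermediate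
6 | (R)-4-[4-(benzyloxy)-3,5-dimethoxyphenyl]-3-(methoxycarbonyl)butanoic acid | COC(=O)[C@@H](CC(=O)O)Cc1cc(OC)c(OCc2ccccc2)c(OC)c1 | intermediate
7 | (R)-4-[4-(benzyloxy)-3,5-dimethoxyphenyl]-3-(hydroxymethyl)butanoic acid | OC[C@@H](CC(=O)O)Cc1cc(OC)c(OCc2ccccc2)c(OC)c1 | intermediate (not isolated)
8 | (R)-4-[4-(benzyloxy)-3,5-dimethoxybenzyl]dihydrofuran-2(3H)-one | O=C1OC[C@H](Cc2cc(OC)c(OCc3ccccc3)c(OC)c2)C1 | intermediate
9 | (4R)-4-[4-(benzyloxy)-3,5-dimethoxybenzyl]-3-(trifluoroacetyl)dihydrofuran-2(3H)-one (C3 epimers and enol form) | O=C(C1C(=O)OC[C@@H]1Cc1cc(OC)c(OCc2ccccc2)c(OC)c1)C(F)(F)F | intermediate (not isolated)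
10 | (R)-4-[4-(benzyloxy)-3,5-dimethoxybenzyl]-3-diazodihydrofuran-2(3H)-one | [N-]=[N+]=C1C(=O)OC[C@@H]1Cc1cc(OC)c(OCc2ccccc2)c(OC)c1 | intermediate
11 | 4-(benzyloxy)-3-methoxybenzyl alcohol | COc1cc(CO)ccc1OCc1ccccc1 | starting material
12 | 4-(benzyloxy)-3-methoxybenzyl chloride | COc1cc(CCl)ccc1OCc1ccccc1 | intermediate
13 | bis[4-(benzyloxy)-3-methoxybenzyl] ether | COc1cc(COCc2ccc(OCc3ccccc3)c(OC)c2)ccc1OCc1ccccc1 | intermediate
14 | copper carbene at C3 of the lactone derived from 10 (hfacac ligand not drawn) | [Cu]=C1C(=O)OC[C@@H]1Cc1cc(OC)c(OCc2ccccc2)c(OC)c1 | intermediate (not isolated)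
15 | oxonium ylide from 14 and 13: lactone enolate with a bis[4-(benzyloxy)-3-methoxybenzyl]oxonium group on C3 | COc1cc(C[O+](Cc2ccc(OCc3ccccc3)c(OC)c2)C2=C([O-])OC[C@@H]2Cc2cc(OC)c(OCc3ccccc3)c(OC)c2)ccc1OCc1ccccc1 | intermediate (not isolated)
16 | (3S,4S)-3-[4-(benzyloxy)-3-methoxybenzyl]-3-{[4-(benzyloxy)-3-methoxybenzyl]oxy}-4-[4-(benzyloxy)-3,5-dimethoxybenzyl]dihydrofuran-2(3H)-one | COc1cc(C[C@@]2(OCc3ccc(OCc4ccccc4)c(OC)c3)C(=O)OC[C@@H]2Cc2cc(OC)c(OCc3ccccc3)c(OC)c2)ccc1OCc1ccccc1 | intermediate
17 | (3S,4S)-3-hydroxy-3-(4-hydroxy-3-methoxybenzyl)-4-(4-hydroxy-3,5-dimethoxybenzyl)dihydrofuran-2(3H)-one | COc1cc(C[C@@]2(O)C(=O)OC[C@@H]2Cc2cc(OC)c(O)c(OC)c2)ccc1O | target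

Total step count: 9. Longest linear sequence: 7 steps (1, 2, 3, 4, 5, 8, 9); steps 6 and 7 form the side branch.

Steps most likely to fail

1. Step 8 (carbene capture and Stevens shift). The carbene may be consumed by 1,2-hydride shift from C4–H or by benzylic C–H insertion before the ether oxygen traps it. The arylmethyl radical may also recombine on both faces of the ylide. The fallback uses known enolate chemistry and makes the two C3 bonds one after the other. Lactone 8 is converted into its potassium enolate (KN(SiMe3)2, THF, −78 °C) and hydroxylated with 2-(phenylsulfonyl)-3-phenyloxaziridine to give (3R,4S)-4-[4-(benzyloxy)-3,5-dimethoxybenzyl]-3-hydroxydihydrofuran-2(3H)-one F1. The dianion of F1 (LiN(iPr)2, 2.2 equiv, THF/HMPA, −78 °C) is alkylated with chloride 12 in the presence of NaI on the face anti to the C4 arm. This should give (3S,4S)-3-[4-(benzyloxy)-3-methoxybenzyl]-4-[4-(benzyloxy)-3,5-dimethoxybenzyl]-3-hydroxydihydrofuran-2(3H)-one F2 with the arylmethyl groups trans. Hydrogenolysis of its two aryl benzyl ethers (H2, Pd/C, EtOAc/EtOH) then gives 17. The fallback sets out from 8 and rejoins the route at 17.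

2. Step 9 (global hydrogenolysis). The hindered tertiary benzylic ether may be cleaved only slowly, so that partly deprotected material accumulates. The fallback replaces hydrogenolysis by Lewis-acid debenzylation. BCl3 with pentamethylbenzene as cation scavenger in CH2Cl2 at −78 °C should cleave the three aryl benzyl ethers and the electron-rich tertiary benzylic ether of 16, while methyl ethers and lactone survive. It sets out from 16 and arrives directly at 17 without a new isolated compound.

3. Step 3 (asymmetric hydrogenation). Enantioselectivity may be too low, or the sense of induction reversed, with this 3,4,5-trioxygenated arylidene. The fallback is a classical resolution. Alkene 5 is hydrogenated with the achiral catalyst [Rh(cod)(dppb)]BF4 (H2, MeOH, Et3N) to racemic 4-[4-(benzyloxy)-3,5-dimethoxyphenyl]-3-(methoxycarbonyl)butanoic acid F3. The 1-phenylethylammonium salt of the (R)-acid F4 is crystallised to constant rotation and then acidified to release 6. The amine antipode whose salt with the (R)-acid is the less soluble one is chosen by a small screen. The fallback sets out from 5 and rejoins the route at 6.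

Further compounds
F1 | step 8 | (3R,4S)-4-[4-(benzyloxy)-3,5-dimethoxybenzyl]-3-hydroxydihydrofuran-2(3H)-one | O[C@H]1C(=O)OC[C@@H]1Cc1cc(OC)c(OCc2ccccc2)c(OC)c1
F2 | step 8 | (3S,4S)-3-[4-(benzyloxy)-3-methoxybenzyl]-4-[4-(benzyloxy)-3,5-dimethoxybenzyl]-3-hydroxydihydrofuran-2(3H)-one | COc1cc(C[C@@]2(O)C(=O)OC[C@@H]2Cc2cc(OC)c(OCc3ccccc3)c(OC)c2)ccc1OCc1ccccc1
F0 | step 9 | none | none
F3 | step 3 | racemic 4-[4-(benzyloxy)-3,5-dimethoxyphenyl]-3-(methoxycarbonyl)butanoic acid | COC(=O)C(CC(=O)O)Cc1cc(OC)c(OCc2ccccc2)c(OC)c1
F4 | step 3 | 1-phenylethylammonium (R)-4-[4-(benzyloxy)-3,5-dimethoxyphenyl]-3-(methoxycarbonyl)butanoate (one amine enantiomer; its configuration is not encoded in the SMILES) | COC(=O)[C@@H](CC(=O)[O-])Cc1cc(OC)c(OCc2ccccc2)c(OC)c1.CC([NH3+])c1ccccc1
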